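**Plan**

1. Numbering: C1 = ring C(OH) carrying the butenoyl group (C2 = its C=O, C3=C4 = propenyl carbons), C5 = CH–O-isovalerate, C6 = lactone CH–O, C7 = lactone CH, C8 = CH2, C9 = CHOH, C10 = CHCH3, C11/C12/C13 = lactone α-carbon, lactone C=O and exocyclic CH2. In the cycloheptane ring the tertiary carbinol C1 is bonded to the oxygenated C5, so with C5 as a ketone the pair C1(OH)–C5(=O) is an α-ketol, the pattern a benzoin reaction produces.
2. Late cuts: C2–C3 (Z-propenyl addition to a C2 aldehyde, then oxidation), the C5 O-acyl bond, C11=C13 (methylenation) and the lactone C12–O bond. Key cut: ring bond C1–C5, leading to an open chain with a C5 aldehyde and a C1 ketone activated by a C2 dimethyl acetal.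
3. Chain cuts: C1–C2 (dithiane acyl anion plus Weinreb amide), C9–C10 (auxiliary-controlled syn aldol), C7–C11 (Michael addition of tert-butyl acetate enolate to a butenolide whose carbonyl carbon becomes C9).
4. Forward order: butenolide, trans Michael adduct, opened and C6-benzylated C9 aldehyde, aldol, α-keto acetal, C5 aldehyde, seven-membered ring (the only carbocycle), cis-fused γ-lactone, then methylene, isovalerate and enone.
5. Stereochemistry: C6 from (R)-5-(hydroxymethyl)butyrolactone; C7 by addition anti to the C6 substituent; C9 and C10 from the oxazolidinone auxiliary; C1 in the ring closure (substrate bias plus chiral carbene); C5 by hydroxyl-directed reduction from the C1 hydroxyl; the Z olefin from (Z)-1-bromopropene.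

Key step: step 14

Remark: (R)-5-(hydroxymethyl)dihydrofuran-2(3H)-one (the D-glutamic-acid-derived lactone) is taken as the commercial chiral-pool starting material.
Remark: C8 in 3, C11 in 23 and 24, and C2 in 29 and 32 arise as epimer mixtures; this is harmless because each of these centres becomes sp2 again.
Remark: the CIP letter at C1 is R in 19 and 32 and S elsewhere only because substituent priorities change; the centre is never inverted.

Step 1
Reactants: 1 (R)-5-(hydroxymethyl)dihydrofuran-2(3H)-one
Product: 2 (R)-5-[(tert-butyldimethylsilyloxy)methyl]dihydrofuran-2(3H)-one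
Conditions: TBSCl, imidazole, DMF, 0 °C to rt
Reagents that add atoms: tert-butyldimethylsilyl chloride, CC(C)(C)[Si](C)(C)Cl
Why: Standard silyl ether formation on the primary alcohol masks the future C5 oxygen; the C6 stereocentre is taken unchanged from the chiral pool.

Step 2
Reactants: 2 (R)-5-[(tert-butyldimethylsilyloxy)methyl]dihydrofuran-2(3H)-one
Product: 4 (R)-5-[(tert-butyldimethylsilyloxy)methyl]furan-2(5H)-one, via α-phenylselanyl lactone 3 (not isolated)
Conditions: LiN(i-Pr)2, THF, −78 °C, then PhSeBr; then 30% H2O2, pyridine, CH2Cl2, 0 °C to rt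
Reagents that add atoms: none
Why: α-Selenenylation of the lactone lithium enolate followed by selenoxide syn-elimination is the standard dehydrogenation of a γ-butyrolactone to the butenolide and does not touch C6.

Step 3
Reactants: 4 (R)-5-[(tert-butyldimethylsilyloxy)methyl]furan-2(5H)-one; 5 tert-butyl acetate
Product: 6 trans lactone tert-butyl 2-[(2R,3S)-2-[(tert-butyldimethylsilyloxy)methyl]-5-oxooxolan-3-yl]acetate
Conditions: 5, LiN(i-Pr)2, THF, −78 °C; then 4, −78 °C; AcOH quench
Reagents that add atoms: none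
Why: Michael addition of the lithium ester enolate to the butenolide should occur on the face anti to the C6 silyloxymethyl group, setting C7 trans to it (7S), and at −78 °C conjugate addition should outrun deprotonation at C6.

Step 4
Reactants: 6 trans lactone
Product: 7 tert-butyl (3S,4R)-5-(tert-butyldimethylsilyloxy)-4-hydroxy-3-[2-[methoxy(methyl)amino]-2-oxoethyl]pentanoate
Conditions: MeNHOMe·HCl, Me3Al, CH2Cl2, 0 °C
Reagents that add atoms: N,O-dimethylhydroxylamine hydrochloride, CNOC.Cl
Why: Aminolysis of the lactone with the aluminium amide (Weinreb amide formation) opens the ring at the old lactone carbonyl, now C9, while the bulky tert-butyl ester is not attacked.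

Step 5
Reactants: 7 γ-hydroxy Weinreb amide
Product: 8 tert-butyl (3S,4R)-4-(benzyloxy)-5-(tert-butyldimethylsilyloxy)-3-[2-[methoxy(methyl)amino]-2-oxoethyl]pentanoate
Conditions: BnOC(=NH)CCl3, TfOH (cat.), CH2Cl2/cyclohexane, 0 °C
Reagents that add atoms: benzyl 2,2,2-trichloroacetimidate, N=C(OCc1ccccc1)C(Cl)(Cl)Cl
Why: Acid-catalysed O-benzylation with the trichloroacetimidate avoids the alkoxide that would re-close the lactone, and the benzyl ether is a poor leaving group next to the later C5 aldehyde.

Step 6
Reactants: 8 C6 benzyl ether Weinreb amide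
Product: 9 tert-butyl (3S,4R)-4-(benzyloxy)-5-(tert-butyldimethylsilyloxy)-3-(2-oxoethyl)pentanoate (C9 aldehyde)
Conditions: i-Bu2AlH, THF, −78 °C; aq. potassium sodium tartrate
Reagents that add atoms: none
Why: Reduction of the Weinreb amide stops at the aldehyde because of the stable chelated tetrahedral intermediate, and at −78 °C the tert-butyl ester reacts much more slowly.

Step 7
Reactants: 9 C9 aldehyde; 10 (S)-4-benzyl-3-propanoyloxazolidin-2-one
Product: 11 syn-aldol imide (6R,7S,9R,10S) with C9-OH and C10-CH3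
Conditions: 10, Bu2BOTf, i-Pr2NEt, CH2Cl2, 0 °C; then 9, −78 to 0 °C; pH 7 buffer, MeOH, H2O2
Reagents that add atoms: none
Why: Evans syn aldol reaction in which the (Z)-boron enolate reacts through a chair Zimmerman–Traxler transition state on the face opposite the benzyl group of the (S)-auxiliary, setting 9R and 10S irrespective of the remote C7 centre.

Step 8
Reactants: 11 syn-aldol imide
Product: 12 C1 N-methoxy-N-methylamide with free C9-OH (6R,7S,9R,10S)
Conditions: MeNHOMe·HCl, Me3Al, THF, −20 to 0 °C
Reagents that add atoms: N,O-dimethylhydroxylamine hydrochloride, CNOC.Cl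
Why: Transamidation of the β-hydroxy imide with the aluminium amide (Weinreb amide formation), assisted by the free hydroxyl, removes the auxiliary without epimerising C10.

Step 9
Reactants: 12 β-hydroxy Weinreb amide
Product: 13 C9 tert-butyldimethylsilyl ether of the Weinreb amide (6R,7S,9R,10S)
Conditions: TBSOTf, 2,6-lutidine, CH2Cl2, −78 to 0 °C
Reagents that add atoms: tert-butyldimethylsilyl triflate, CC(C)(C)[Si](C)(C)OS(=O)(=O)C(F)(F)F
Why: Silylation of the hindered secondary alcohol with the silyl triflate gives the ether that has to last until the final step.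

Step 10
Reactants: 13 C9-silylated Weinreb amide; 14 1,3-dithiane
Product: 15 C1 ketone carrying a 1,3-dithian-2-yl group as C2 (6R,7S,9R,10S)
Conditions: 14, n-BuLi, THF, −30 °C; then 13, −78 to −40 °C; AcOH quench at −78 °C
Reagents that add atoms: none
Why: Corey–Seebach acyl anion addition to the Weinreb amide, where the chelated tetrahedral adduct prevents over-addition and keeps C10 from enolising until the cold acidic quench, while the tert-butyl ester should not react at −78 °C.

Step 11
Reactants: 15 acyl dithiane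
Product: 16 α-keto dimethyl acetal with C1 ketone and C2 = CH(OMe)2 (6R,7S,9R,10S)
Conditions: Hg(ClO4)2, CaCO3, MeOH/THF, 0 °C to rt
Reagents that add atoms: methanol, CO
Why: Mercury-assisted solvolysis of the dithioacetal in methanol (transacetalisation), buffered with CaCO3 so that the silyl ethers and the C10 centre α to the ketone are not affected.

Step 12
Reactants: 16 α-keto dimethyl acetal
Product: 17 C5 primary alcohol (6R,7S,9R,10S)
Conditions: HF·pyridine, pyridine, THF, 0 °C
Reagents that add atoms: none
Why: Buffered fluoride desilylation cleaves the unhindered primary silyl ether far faster than the secondary one at C9, which is flanked by the C10 branch.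

Step 13
Reactants: 17 C5 primary alcohol
Product: 18 open-chain C5 aldehyde with C6-OBn and C1 α-keto dimethyl acetal (6R,7S,9R,10S)
Conditions: Dess–Martin periodinane, NaHCO3, CH2Cl2, 0 °C to rt
Reagents that add atoms: none
Why: Dess–Martin oxidation under buffered conditions gives the α-benzyloxy aldehyde without epimerising C6; the aldehyde is used at once.

Step 14
Reactants: 18 open-chain C5 aldehyde / C1 α-keto dimethyl acetal
Product: 19 cycloheptanone α-ketol with C5 ketone and C1-OH bearing CH(OMe)2 (1R,6R,7S,9R,10S)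
Conditions: (5aS,10bR)-2-(pentafluorophenyl)-5a,10b-dihydro-4H,6H-indeno[2,1-b][1,2,4]triazolo[4,3-d][1,4]oxazin-2-ium tetrafluoroborate (20 mol %), i-Pr2NEt (20 mol %), PhMe (0.01 M), 40 °C
Reagents that add atoms: none
Why: Proposed new method: the carbene freed from the triazolium salt adds to the C5 aldehyde and proton transfer gives the Breslow intermediate, an acyl anion equivalent that attacks the C1 carbonyl; proton transfer and loss of the carbene then release the tertiary α-ketol. The closest known reactions are intramolecular aldehyde–ketone crossed benzoin cyclisations to five- and six-membered α-ketols and intermolecular benzoin reactions of aldehydes with α-keto esters, so closure of a seven-membered ring onto an α-branched ketone is an extrapolation. The cycloheptanone closes in a 7-exo-trig mode. The new C1 stereocentre is fixed in the cyclic transition state, in which the bulky dimethoxymethyl group should lie anti to the vicinal C10 methyl and on the side of the C9 silyloxy group, and the chiral carbene is chosen as the enantiomer expected to reinforce this bias; reversibility of the benzoin step should also favour this isomer. The step needs cross- over homo-coupling (high dilution, α-branched aldehyde, ketone activated inductively by its two α-methoxy groups), no redox elimination or Stetter pathway (benzyl ether as a poor leaving group at C6, no Michael acceptor in 18) and no base damage at C6, C10 or the C9 silyloxy group (electron-poor triazolium deprotonated by a substoichiometric tertiary amine).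

Step 15
Reactants: 19 cycloheptanone α-ketol
Product: 20 trans-1,5-diol (1S,5S,6R,7S,9R,10S)
Conditions: Me4NBH(OAc)3, MeCN/AcOH, −30 to 0 °C
Reagents that add atoms: none
Why: Hydroxyl-directed (Saksena–Evans) reduction in which the triacetoxyborohydride exchanges onto the C1 hydroxyl and delivers hydride intramolecularly to the carbonyl face syn to the C1–O bond, which should give the trans-diol (5S); the reagent reduces neither undirected ketones nor esters.

Step 16
Reactants: 20 trans-1,5-diol
Product: 22 cis-fused γ-lactone diol (C6–O–C12 lactone; free C1-OH/C5-OH; C9-OTBS; C2 dimethyl acetal), via C6 alcohol 21 (not isolated)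
Conditions: H2 (1 atm), Pd(OH)2/C, EtOAc, rt; then KOt-Bu (0.2 equiv), THF, 0 °C
Reagents that add atoms: none
Why: Hydrogenolysis of the benzyl ether followed by alkoxide-catalysed lactonisation (5-exo-trig acyl substitution with loss of tert-butoxide); the C6 hydroxyl is cis to the C7 acetate arm, so the cis-fused γ-lactone can form.

Step 17
Reactants: 22 cis-fused γ-lactone diol
Product: 25 α-methylene lactone diol, via Mannich base 23 (not isolated), via trimethylammonium iodide 24 (not isolated)
Conditions: LiN(i-Pr)2 (4 equiv), THF, −78 to −40 °C, then CH2=NMe2+ I−, −78 °C to rt; MeI, MeOH, rt; aq. NaHCO3, CH2Cl2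
Reagents that add atoms: Eschenmoser's salt (N,N-dimethylmethyleneiminium iodide), C=[N+](C)C.[I-]
Why: Standard α-methylenation of a γ-lactone by Mannich reaction of the lithium enolate with Eschenmoser's salt, N-methylation and base-induced Hofmann-type (E1cB) elimination, the two hydroxyls being carried as lithium alkoxides.

Step 18
Reactants: 25 α-methylene lactone diol; 26 3-methylbutanoic anhydride (isovaleric anhydride)
Product: 27 C5 isovalerate with free tertiary C1-OH
Conditions: 26, DMAP, Et3N, CH2Cl2, rt
Reagents that add atoms: none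
Why: DMAP-catalysed acylation (Steglich-type acyl transfer) is selective for the secondary C5 hydroxyl over the tertiary C1 hydroxyl, and C9 is still silylated.

Step 19
Reactants: 27 C5 isovalerate
Product: 30 C2 aldehyde with C1-OSiEt3, via C1 triethylsilyl ether 28 (not isolated), via lutidinium triflate 29 (not isolated)
Conditions: Et3SiOTf, 2,6-lutidine, CH2Cl2, 0 °C to rt; then H2O
Reagents that add atoms: triethylsilyl triflate, CC[Si](CC)(CC)OS(=O)(=O)C(F)(F)F; water, O
Why: The silyl triflate/2,6-lutidine pair first silylates the tertiary hydroxyl and then ionises the dimethyl acetal to a pyridinium-type salt that water hydrolyses to the aldehyde, a non-acidic acetal cleavage that spares the TBS ether, both esters and the methylene lactone and blocks α-ketol rearrangement of the aldehyde.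

Step 20
Reactants: 30 C2 aldehyde; 31 (Z)-1-bromoprop-1-ene
Product: 32 C2 allylic alcohol with (Z)-propenyl group (C2 epimers)
Conditions: 31, t-BuLi (2 equiv), Et2O, −78 °C; CeCl3, THF, −78 °C; then 30, −78 °C
Reagents that add atoms: none
Why: Stereoretentive bromine–lithium exchange gives the configurationally stable (Z)-alkenyllithium, whose cerium derivative (organocerium 1,2-addition) is non-basic and selective for the aldehyde over the esters and the methylene lactone; the configuration of the new C2 carbinol is irrelevant.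

Step 21
Reactants: 32 C2 allylic alcohol
Product: 33 bis-silylated (Z)-enone
Conditions: Dess–Martin periodinane, NaHCO3, CH2Cl2, 0 °C
Reagents that add atoms: none
Why: Dess–Martin oxidation of both C2 epimers converges on the (Z)-enone under neutral buffered conditions that should not isomerise the cis double bond, the silylated C1 oxygen excluding glycol cleavage.

Step 22
Reactants: 33 bis-silylated (Z)-enone
Product: 34 target CNP0186412.2
Conditions: HF·pyridine, pyridine, THF, 0 °C to rt
Reagents that add atoms: none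
Why: Fluoride-induced desilylation with buffered HF·pyridine removes both silyl ethers without affecting the esters, the enone or the methylene lactone.

**Compound list**

1 | (R)-5-(hydroxymethyl)dihydrofuran-2(3H)-one | OC[C@H]1CCC(=O)O1 | starting material
2 | (R)-5-[(tert-butyldimethylsilyloxy)methyl]dihydrofuran-2(3H)-one | CC(C)(C)[Si](C)(C)OC[C@H]1CCC(=O)O1 | intermediate
3 | (5R)-5-[(tert-butyldimethylsilyloxy)methyl]-3-(phenylselanyl)dihydrofuran-2(3H)-one, C3 epimers | CC(C)(C)[Si](C)(C)OC[C@H]1CC([Se]c2ccccc2)C(=O)O1 | intermediate (not isolated)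
4 | (R)-5-[(tert-butyldimethylsilyloxy)methyl]furan-2(5H)-one | CC(C)(C)[Si](C)(C)OC[C@H]1C=CC(=O)O1 | intermediate
5 | tert-butyl acetate | CC(=O)OC(C)(C)C | starting material
6 | tert-butyl 2-[(2R,3S)-2-[(tert-butyldimethylsilyloxy)methyl]-5-oxooxolan-3-yl]acetate (trans; 6R,7S in target numbering) | CC(C)(C)[Si](C)(C)OC[C@H]1[C@H](CC(=O)OC(C)(C)C)CC(=O)O1 | intermediate
7 | tert-butyl (3S,4R)-5-(tert-butyldimethylsilyloxy)-4-hydroxy-3-[2-[methoxy(methyl)amino]-2-oxoethyl]pentanoate | CC(C)(C)[Si](C)(C)OC[C@H](O)[C@H](CC(=O)OC(C)(C)C)CC(=O)N(C)OC | intermediate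
8 | tert-butyl (3S,4R)-4-(benzyloxy)-5-(tert-butyldimethylsilyloxy)-3-[2-[methoxy(methyl)amino]-2-oxoethyl]pentanoate | CC(C)(C)[Si](C)(C)OC[C@H](OCc1ccccc1)[C@H](CC(=O)OC(C)(C)C)CC(=O)N(C)OC | intermediate
9 | tert-butyl (3S,4R)-4-(benzyloxy)-5-(tert-butyldimethylsilyloxy)-3-(2-oxoethyl)pentanoate | CC(C)(C)[Si](C)(C)OC[C@H](OCc1ccccc1)[C@H](CC(=O)OC(C)(C)C)CC=O | intermediate
10 | (S)-4-benzyl-3-propanoyloxazolidin-2-one | CCC(=O)N1[C@@H](Cc2ccccc2)COC1=O | starting material
11 | (S)-4-benzyl-3-[(2S,3R,5S,6R)-6-(benzyloxy)-5-(2-tert-butoxy-2-oxoethyl)-7-(tert-butyldimethylsilyloxy)-3-hydroxy-2-methylheptanoyl]oxazolidin-2-one (6R,7S,9R,10S in target numbering) | CC(C)(C)[Si](C)(C)OC[C@H](OCc1ccccc1)[C@H](CC(=O)OC(C)(C)C)C[C@@H](O)[C@H](C)C(=O)N1[C@@H](Cc2ccccc2)COC1=O | intermediate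
12 | open-chain Weinreb amide (6R,7S,9R,10S): C1 = C(O)N(OMe)Me, C10-CH3, C9-OH, C7-CH2CO2t-Bu, C6-OBn, C5-OTBS | CC(C)(C)[Si](C)(C)OC[C@H](OCc1ccccc1)[C@H](CC(=O)OC(C)(C)C)C[C@@H](O)[C@H](C)C(=O)N(C)OC | intermediate
13 | as 12 with C9-OTBS (6R,7S,9R,10S) | CC(C)(C)[Si](C)(C)OC[C@H](OCc1ccccc1)[C@H](CC(=O)OC(C)(C)C)C[C@@H](O[Si](C)(C)C(C)(C)C)[C@H](C)C(=O)N(C)OC | intermediate
14 | 1,3-dithiane | C1CSCSC1 | starting material
15 | acyl dithiane (6R,7S,9R,10S): C1 ketone with 1,3-dithian-2-yl as C2 | CC(C)(C)[Si](C)(C)OC[C@H](OCc1ccccc1)[C@H](CC(=O)OC(C)(C)C)C[C@@H](O[Si](C)(C)C(C)(C)C)[C@H](C)C(=O)C1SCCCS1 | intermediate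
16 | α-keto dimethyl acetal (6R,7S,9R,10S): C1 ketone, C2 = CH(OMe)2, C5-OTBS | CC(C)(C)[Si](C)(C)OC[C@H](OCc1ccccc1)[C@H](CC(=O)OC(C)(C)C)C[C@@H](O[Si](C)(C)C(C)(C)C)[C@H](C)C(=O)C(OC)OC | intermediate
17 | C5 primary alcohol of 16 (6R,7S,9R,10S) | OC[C@H](OCc1ccccc1)[C@H](CC(=O)OC(C)(C)C)C[C@@H](O[Si](C)(C)C(C)(C)C)[C@H](C)C(=O)C(OC)OC | intermediate
18 | open-chain C5 aldehyde with C6-OBn, C7-CH2CO2t-Bu, C9-OTBS, C10-CH3, C1 ketone and C2 dimethyl acetal (6R,7S,9R,10S) | O=C[C@H](OCc1ccccc1)[C@H](CC(=O)OC(C)(C)C)C[C@@H](O[Si](C)(C)C(C)(C)C)[C@H](C)C(=O)C(OC)OC | intermediate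
19 | cycloheptanone α-ketol (1R,6R,7S,9R,10S): C5 ketone, C1-OH and C1-CH(OMe)2, C6-OBn, C7-CH2CO2t-Bu, C9-OTBS, C10-CH3 | O=C1[C@H](OCc2ccccc2)[C@H](CC(=O)OC(C)(C)C)C[C@@H](O[Si](C)(C)C(C)(C)C)[C@H](C)[C@@]1(O)C(OC)OC | intermediate
20 | trans-1,5-diol (1S,5S,6R,7S,9R,10S) | O[C@H]1[C@H](OCc2ccccc2)[C@H](CC(=O)OC(C)(C)C)C[C@@H](O[Si](C)(C)C(C)(C)C)[C@H](C)[C@@]1(O)C(OC)OC | intermediate
21 | C1,C5,C6-triol tert-butyl ester (1S,5S,6R,7S,9R,10S) | O[C@H]1[C@H](O)[C@H](CC(=O)OC(C)(C)C)C[C@@H](O[Si](C)(C)C(C)(C)C)[C@H](C)[C@@]1(O)C(OC)OC | intermediate (not isolated)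
22 | cis-fused γ-lactone (C6–O–C12) with free C1-OH and C5-OH, C9-OTBS, C2 dimethyl acetal (1S,5S,6R,7S,9R,10S) | C1C(=O)O[C@@H]2[C@H]1C[C@@H](O[Si](C)(C)C(C)(C)C)[C@H](C)[C@@](O)(C(OC)OC)[C@H]2O | intermediate
23 | C11-(dimethylaminomethyl) lactone, C11 epimers | CN(C)CC1C(=O)O[C@@H]2[C@H]1C[C@@H](O[Si](C)(C)C(C)(C)C)[C@H](C)[C@@](O)(C(OC)OC)[C@H]2O | intermediate (not isolated)
24 | C11-(trimethylammoniomethyl) lactone iodide, C11 epimers | C[N+](C)(C)CC1C(=O)O[C@@H]2[C@H]1C[C@@H](O[Si](C)(C)C(C)(C)C)[C@H](C)[C@@](O)(C(OC)OC)[C@H]2O.[I-] | intermediate (not isolated)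
25 | α-methylene γ-lactone diol (1S,5S,6R,7S,9R,10S) | C=C1C(=O)O[C@@H]2[C@H]1C[C@@H](O[Si](C)(C)C(C)(C)C)[C@H](C)[C@@](O)(C(OC)OC)[C@H]2O | intermediate
26 | 3-methylbutanoic anhydride (isovaleric anhydride) | CC(C)CC(=O)OC(=O)CC(C)C | starting material
27 | C5 isovalerate of 25 (1S,5S,6R,7S,9R,10S) | C=C1C(=O)O[C@@H]2[C@H]1C[C@@H](O[Si](C)(C)C(C)(C)C)[C@H](C)[C@@](O)(C(OC)OC)[C@H]2OC(=O)CC(C)C | intermediate
28 | C1 triethylsilyl ether of 27 | C=C1C(=O)O[C@@H]2[C@H]1C[C@@H](O[Si](C)(C)C(C)(C)C)[C@H](C)[C@@](O[Si](CC)(CC)CC)(C(OC)OC)[C@H]2OC(=O)CC(C)C | intermediate (not isolated)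
29 | 1-(α-methoxyalkyl)-2,6-dimethylpyridinium triflate at C2, C2 epimers | C=C1C(=O)O[C@@H]2[C@H]1C[C@@H](O[Si](C)(C)C(C)(C)C)[C@H](C)[C@@](O[Si](CC)(CC)CC)(C(OC)[n+]3c(C)cccc3C)[C@H]2OC(=O)CC(C)C.[O-]S(=O)(=O)C(F)(F)F | intermediate (not isolated)
30 | C2 aldehyde with C1-OSiEt3, C5 isovalerate, C9-OTBS, α-methylene lactone (1S,5S,6R,7S,9R,10S) | C=C1C(=O)O[C@@H]2[C@H]1C[C@@H](O[Si](C)(C)C(C)(C)C)[C@H](C)[C@@](O[Si](CC)(CC)CC)(C=O)[C@H]2OC(=O)CC(C)C | intermediate
31 | (Z)-1-bromoprop-1-ene | C/C=C\Br | starting material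
32 | C2 allylic alcohol with (Z)-prop-1-enyl group, C2 epimers (1R,5S,6R,7S,9R,10S) | C=C1C(=O)O[C@@H]2[C@H]1C[C@@H](O[Si](C)(C)C(C)(C)C)[C@H](C)[C@@](O[Si](CC)(CC)CC)(C(O)/C=C\C)[C@H]2OC(=O)CC(C)C | intermediate
33 | (Z)-enone with C1-OSiEt3 and C9-OTBS (1S,5S,6R,7S,9R,10S) | C=C1C(=O)O[C@@H]2[C@H]1C[C@@H](O[Si](C)(C)C(C)(C)C)[C@H](C)[C@@](O[Si](CC)(CC)CC)(C(=O)/C=C\C)[C@H]2OC(=O)CC(C)C | intermediate
34 | CNP0186412.2: cis-fused α-methylene γ-lactone on a cycloheptane with C1-OH and (Z)-but-2-enoyl at C1, C5 isovalerate, C9-OH, C10-CH3 (1S,5S,6R,7S,9R,10S) | C=C1C(=O)O[C@@H]2[C@H]1C[C@@H](O)[C@H](C)[C@@](O)(C(=O)/C=C\C)[C@H]2OC(=O)CC(C)C | target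

**Step count and risks**

Total step count: 22. Longest linear sequence: 22 steps (1 to 34); compounds 5, 10, 14, 26 and 31 are commercial and enter directly.

Steps most likely to fail:

Step 14 (proposed new method). Closure of the seven-membered ring onto the hindered ketone may be too slow. Aldehyde homo-coupling, base-mediated aldol closure between the enolisable positions and the two carbonyls, epimerisation at C6 or C10, or attack on the wrong face of the C1 carbonyl could then take over. The fallback uses known chemistry, sets out from 18 and comes back at 19. Reductive keto–aldehyde pinacol cyclisation with SmI2 (divalent samarium; THF, t-BuOH, −78 °C, high dilution) should give the cycloheptane-1,5-diol F1 with the C5 configuration left open; the ketyl of the more easily reduced aldehyde adds to the C1 ketone within a samarium chelate. Parikh–Doering oxidation (SO3·pyridine, DMSO, i-Pr2NEt) of the secondary C5 carbinol, which does not cleave the glycol, then gives ketol 19, and step 15 resets C5.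

Step 17. Enolate formation next to two lithium alkoxides may be incomplete, or the polyanion may aggregate, so that the lactone is recovered or the Mannich salt is consumed at oxygen. The fallback sets out from 22 and comes back at 25 without a strong amide base. Carboxylation of the lactone α-position with methoxymagnesium methyl carbonate (DMF, 120 °C) gives the α-carboxy lactone F2. Decarboxylative Mannich methylenation with aqueous formaldehyde and diethylamine (NaOAc, AcOH) then delivers 25.

Step 10. The lithiated dithiane may deprotonate the tert-butyl ester α-CH2 instead of adding to the hindered α-branched amide. The ester enolate could then close onto the amide in a six-membered Dieckmann-type reaction, or slow addition could leave the amide unchanged. The fallback is an oxidation-state detour that sets out from 13 and comes back at 15. Reduction with i-Bu2AlH (THF, −78 °C) gives the C1 aldehyde F3. Fast addition of 2-lithio-1,3-dithiane at −78 °C gives the dithianyl carbinol F4. Dess–Martin oxidation then gives the acyl dithiane 15.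

Further compounds
F1 | step 14 | cycloheptane-1,5-diol from pinacol closure (C5 epimers; other centres as in 19) | OC1[C@H](OCc2ccccc2)[C@H](CC(=O)OC(C)(C)C)C[C@@H](O[Si](C)(C)C(C)(C)C)[C@H](C)[C@@]1(O)C(OC)OC
F2 | step 17 | C11-carboxy γ-lactone diol (C11 epimers) | OC(=O)C1C(=O)O[C@@H]2[C@H]1C[C@@H](O[Si](C)(C)C(C)(C)C)[C@H](C)[C@@](O)(C(OC)OC)[C@H]2O
F3 | step 10 | open-chain C1 aldehyde from reduction of 13 (6R,7S,9R,10S) | CC(C)(C)[Si](C)(C)OC[C@H](OCc1ccccc1)[C@H](CC(=O)OC(C)(C)C)C[C@@H](O[Si](C)(C)C(C)(C)C)[C@H](C)C=O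
F4 | step 10 | C1 carbinol carrying the 1,3-dithian-2-yl group (C1 epimers) | CC(C)(C)[Si](C)(C)OC[C@H](OCc1ccccc1)[C@H](CC(=O)OC(C)(C)C)C[C@@H](O[Si](C)(C)C(C)(C)C)[C@H](C)C(O)C1SCCCS1
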